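**Retrosynthetic overview**

1. The ester is assembled last, in one flask, from three components: 2-(10-bromodecyl)furan, propyne (as its 1,3-dianion) and the 6-bromohex-5-ynoate of the complete alcohol half. The CH2 carbon of the dianion is alkylated by the bromide (bond C9–C10 of the nonadecadiynoate chain, sp3–sp3), and the acetylide that remains is coupled through copper with the bromoalkyne (bond C6–C7, sp–sp).
2. Enabling feature: the propargylic triad C7≡C8–C9H2 of the acyl chain, held between the saturated C10–C19 tether to furan ring A and the second triple bond C5≡C6. It is propyne at the dianion oxidation level, nucleophilic at sp3 C9 and at sp C7 with sharply different reactivity.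
3. Bromoalkyne ester ⇐ Steglich esterification of 6-bromohex-5-ynoic acid with 11-(furan-2-yl)undeca-4,6-diyn-1-ol; diynol ⇐ Cadiot–Chodkiewicz coupling of 2-(hex-5-yn-1-yl)furan with 5-bromopent-4-yn-1-ol.
4. Both 2-alkylfurans ⇐ one batch of 2-furyllithium, divided, + an α,ω-dihalide. No ring is formed at any stage: both furan rings (A on the acyl chain, B on the alkoxy chain) are bought as furan.

Key step: step 9

Remark: the target has no stereocentre and no C=C stereo element, so it is achiral and "single enantiomer" is taken to mean the one compound drawn.

**Route**

Step 1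
Reactants: 1 furan
Product: 2 2-furyllithium
Conditions: 1 (1.1 equiv), n-BuLi (1.0 equiv), THF, −78 to 0 °C, Ar; kept at 0 °C as a titrated solution and drawn on the same day for steps 2 and 3
Reagents that add atoms: n-butyllithium, [Li]CCCC
Why: Deprotonation of furan by n-BuLi at C2, the most acidic C–H (α to oxygen; α-metalation of a heteroarene), should give a THF solution that is stable at 0 °C for hours, so one batch can serve both alkylations.

Step 2
Reactants: 2 2-furyllithium; 3 1,10-dibromodecane
Product: 4 2-(10-bromodecyl)furan
Conditions: solution of 2 (1 equiv) added to 3 (3 equiv), THF, −78 °C to rt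
Reagents that add atoms: none
Why: SN2 alkylation of 2-furyllithium with a primary bromide is the standard route to 2-alkylfurans, and the threefold excess of the dibromide with inverse addition should hold back the second substitution.

Step 3
Reactants: 2 2-furyllithium; 5 1-bromo-4-chlorobutane
Product: 6 2-(4-chlorobutyl)furan
Conditions: solution of 2 (1 equiv), 5 (1.1 equiv), THF, −78 °C to rt
Reagents that add atoms: none
Why: The same SN2 alkylation of 2-furyllithium; bromide is displaced far faster than chloride, so the chloride should survive as the handle for step 4.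

Step 4
Reactants: 6 2-(4-chlorobutyl)furan
Product: 7 2-(hex-5-yn-1-yl)furan
Conditions: HC≡CLi·H2NCH2CH2NH2, NaI (cat.), DMSO, rt
Reagents that add atoms: lithium acetylide–ethylenediamine complex, [Li]C#C.NCCN
Why: SN2 alkynylation of a primary chloride by lithium acetylide in DMSO (iodide catalysis), conditions to which the furan ring is inert.

Step 5
Reactants: 8 pent-4-yn-1-ol
Product: 9 5-bromopent-4-yn-1-ol
Conditions: NBS, AgNO3 (cat.), acetone, rt, dark
Reagents that add atoms: N-bromosuccinimide, O=C1CCC(=O)N1Br
Why: Silver-catalysed electrophilic bromination of a terminal alkyne with NBS through the silver acetylide, which leaves the free hydroxyl untouched.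

Step 6
Reactants: 7 2-(hex-5-yn-1-yl)furan; 9 5-bromopent-4-yn-1-ol
Product: 10 11-(furan-2-yl)undeca-4,6-diyn-1-ol
Conditions: CuCl (cat.), NH2OH·HCl (cat.), 30% aq. n-BuNH2, Et2O, 0 °C to rt
Reagents that add atoms: none
Why: Cadiot–Chodkiewicz coupling, in which the copper(I) acetylide of 7 adds oxidatively to the bromoalkyne and reductive elimination gives the unsymmetrical 1,3-diyne, hydroxylamine keeping copper at +1 to suppress Glaser homocoupling.

Step 7
Reactants: 11 hex-5-ynoic acid
Product: 12 6-bromohex-5-ynoic acid
Conditions: NBS, AgNO3 (cat.), acetone, rt, dark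
Reagents that add atoms: N-bromosuccinimide, O=C1CCC(=O)N1Br
Why: Silver-catalysed bromination of the terminal alkyne with NBS as in step 5; no base is present, so the carboxylic acid should remain a spectator.

Step 8
Reactants: 12 6-bromohex-5-ynoic acid; 10 11-(furan-2-yl)undeca-4,6-diyn-1-ol
Product: 13 11-(furan-2-yl)undeca-4,6-diyn-1-yl 6-bromohex-5-ynoate
Conditions: DCC, DMAP (cat.), CH2Cl2, 0 °C to rt
Reagents that add atoms: none
Why: Steglich esterification (carbodiimide activation, acyl transfer by DMAP) under neutral conditions that the bromoalkyne, the conjugated diyne and the acid-sensitive furan should tolerate.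

Step 9
Reactants: 14 propyne; 4 2-(10-bromodecyl)furan; 13 11-(furan-2-yl)undeca-4,6-diyn-1-yl 6-bromohex-5-ynoate
Product: 18 11-(furan-2-yl)undeca-4,6-diyn-1-yl 19-(furan-2-yl)nonadeca-5,7-diynoate, via 1,3-dilithiopropyne 15 (not isolated), via lithium 13-(furan-2-yl)tridec-1-yn-1-ide 16 (not isolated), via copper(I) 13-(furan-2-yl)tridec-1-yn-1-ide 17 (not isolated)
Conditions: 14, n-BuLi (2.0 equiv), TMEDA, Et2O–hexane, −78 °C to rt; 4 (slight excess), −78 to 0 °C; CuI (1.1 equiv), pyridine–THF, −20 to 0 °C; 13 (0.8 equiv), 0 °C to rt, Ar
Reagents that add atoms: none
Why: Proposed new method: a three-component union in one flask, in which the sp3 carbanion of dianion 15 displaces bromide from 4 (SN2) to form the CH2–CH2 bond C9–C10 of the acyl chain, and the lithium acetylide 16 left behind is transmetalated to copper acetylide 17, which couples with bromoalkyne 13 by oxidative addition and reductive elimination at copper to form the sp–sp bond C6–C7. The closest known reaction types are the propargylation of primary alkyl halides with 1,3-dilithiopropyne, in which the resulting lithium acetylide is trapped by a second electrophile in the same flask, and the coupling of preformed copper(I) acetylides with 1-bromoalkynes in pyridine (the stoichiometric form of the Cadiot–Chodkiewicz reaction); new is their merger, with a bromoalkyne as the second electrophile. No ring is closed and no stereocentre is formed. The step needs site selectivity in the dianion, which the far higher basicity and nucleophilicity of the CH2Li carbon over the acetylide carbon should secure (alkylation at C9 only, giving the alkyne and not an allene because C7 keeps its own sp lone pair). It also needs chemoselectivity in the second event, which the change from lithium to copper should secure, because a copper acetylide leaves the ester of 13, the residual alkyl bromide, the conjugated diyne and both furans untouched and is far less prone to halogen–metal exchange than a lithium acetylide. Bromide 4 is kept in slight excess over 15 so that no sp3 carbanion survives when copper is added, and 13 is the limiting component.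

**Compound list**

1 | furan | c1ccoc1 | starting material
2 | 2-furyllithium | [Li]c1ccco1 | intermediate
3 | 1,10-dibromodecane | BrCCCCCCCCCCBr | starting material
4 | 2-(10-bromodecyl)furan | BrCCCCCCCCCCc1ccco1 | intermediate
5 | 1-bromo-4-chlorobutane | ClCCCCBr | starting material
6 | 2-(4-chlorobutyl)furan | ClCCCCc1ccco1 | intermediate
7 | 2-(hex-5-yn-1-yl)furan | C#CCCCCc1ccco1 | intermediate
8 | pent-4-yn-1-ol | C#CCCCO | starting material
9 | 5-bromopent-4-yn-1-ol | BrC#CCCCO | intermediate
10 | 11-(furan-2-yl)undeca-4,6-diyn-1-ol | OCCCC#CC#CCCCCc1ccco1 | intermediate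
11 | hex-5-ynoic acid | C#CCCCC(=O)O | starting material
12 | 6-bromohex-5-ynoic acid | BrC#CCCCC(=O)O | intermediate
13 | 11-(furan-2-yl)undeca-4,6-diyn-1-yl 6-bromohex-5-ynoate | BrC#CCCCC(=O)OCCCC#CC#CCCCCc1ccco1 | intermediate
14 | propyne | CC#C | starting material
15 | 1,3-dilithiopropyne | [Li]CC#C[Li] | intermediate
16 | lithium 13-(furan-2-yl)tridec-1-yn-1-ide | [Li]C#CCCCCCCCCCCCc1ccco1 | intermediate
17 | copper(I) 13-(furan-2-yl)tridec-1-yn-1-ide | [Cu]C#CCCCCCCCCCCCc1ccco1 | intermediate
18 | 11-(furan-2-yl)undeca-4,6-diyn-1-yl 19-(furan-2-yl)nonadeca-5,7-diynoate | O=C(CCCC#CC#CCCCCCCCCCCCc1ccco1)OCCCC#CC#CCCCCc1ccco1 | target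

**Step count and risks**

Total step count: 9. Longest linear sequence: 6 steps (steps 1, 3, 4, 6, 8, 9, from furan).

Steps most likely to fail:

Step 9 (Proposed new method). Possible failures are proton transfer from the furan C5–H of 4 to the dianion in competition with alkylation, incomplete lithium-to-copper exchange followed by halogen–metal exchange and homocoupling to symmetrical diynes, and attack of a residual lithium species on the ester. The fallback uses known two-component reactions, forms the ester bond last, sets out from 4 and comes back to the route at 18. Bromide 4 would be alkylated with 3-(trimethylsilyl)prop-2-yn-1-yllithium F1 (from 1-(trimethylsilyl)propyne and n-BuLi, THF, −78 to 0 °C), a propargyl anion equivalent that alkylates at CH2, to give trimethyl[13-(furan-2-yl)tridec-1-yn-1-yl]silane F2. Desilylation (K2CO3, MeOH) should give 2-(tridec-12-yn-1-yl)furan F3. Catalytic Cadiot–Chodkiewicz coupling of F3 with bromo acid 12 (CuCl, NH2OH·HCl, aq. n-BuNH2, THF) should give 19-(furan-2-yl)nonadeca-5,7-diynoic acid F4, and Steglich esterification of F4 with diynol 10 (DCC, DMAP, CH2Cl2) should give 18.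

Step 7. The carboxylic acid may cyclise onto the silver- or bromine-activated alkyne (halolactonisation) instead of the alkyne C–H being brominated. The fallback masks the acid, sets out from 11 and comes back at 12. Fischer esterification (MeOH, cat. H2SO4) would give methyl hex-5-ynoate F5, bromination (NBS, cat. AgNO3, acetone) methyl 6-bromohex-5-ynoate F6, and saponification (LiOH, THF–H2O, 0 °C, then mild acidification) 12.

Step 6. Homocoupling of either partner and reduction of the bromoalkyne may give symmetrical diynes that are hard to separate from the product. The fallback builds the second triple bond by elimination instead of coupling it on, sets out from 7 and comes back at 10. Sonogashira coupling of 7 with excess (E)-1,2-dichloroethene (Pd(PPh3)4, CuI, n-BuNH2) would give 2-[(E)-8-chlorooct-7-en-5-yn-1-yl]furan F7. LDA (2.2 equiv, THF, −78 °C) should eliminate HCl and deprotonate the new terminal diyne to give [8-(furan-2-yl)octa-1,3-diyn-1-yl]lithium F8 (not isolated), which would be opened onto oxetane with BF3·OEt2 at −78 °C to give 10.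

**Further compounds**

F1 | step 9 | 3-(trimethylsilyl)prop-2-yn-1-yllithium | [Li]CC#C[Si](C)(C)C
F2 | step 9 | trimethyl[13-(furan-2-yl)tridec-1-yn-1-yl]silane | C[Si](C)(C)C#CCCCCCCCCCCCc1ccco1
F3 | step 9 | 2-(tridec-12-yn-1-yl)furan | C#CCCCCCCCCCCCc1ccco1
F4 | step 9 | 19-(furan-2-yl)nonadeca-5,7-diynoic acid | O=C(O)CCCC#CC#CCCCCCCCCCCCc1ccco1
F5 | step 7 | methyl hex-5-ynoate | C#CCCCC(=O)OC
F6 | step 7 | methyl 6-bromohex-5-ynoate | BrC#CCCCC(=O)OC
F7 | step 6 | 2-[(E)-8-chlorooct-7-en-5-yn-1-yl]furan | Cl/C=C/C#CCCCCc1ccco1
F8 | step 6 | [8-(furan-2-yl)octa-1,3-diyn-1-yl]lithium | [Li]C#CC#CCCCCc1ccco1
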